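**Plan**

- Retrosynthesis: the side-chain ester C–O bond is cut first. Then both carbonyl-to-ring bonds of the naphthazarin (C1–C8a and C4–C4a) are cut, giving 1,4-benzoquinone and a side-chain-bearing succinic anhydride. The anhydride is cut at its Cα–carbinol bond (aldol), and the enal at its C=C bond (cross-metathesis).
- Enabling feature: the quinonoid carbons C1(=O)–C2=C3–C4(=O) are at the oxidation level of the bis-enol of a succinic anhydride, which is a 2,5-bis(silyloxy)furan diene. The ring-fusion carbons C4a/C8a with the peri-oxygens at C5/C8 are one C=C and the two C=O of benzoquinone. The [4+2] adduct, once its temporary oxygen bridge is lost, is a tautomer of naphthazarin, so the core needs no redox change and no protecting group.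
- Forward order: enal by cross-metathesis; aldol builds the whole side chain on a succinate; anhydride; furan formation, cycloaddition and bridge collapse close the quinonoid ring, while the benzenoid ring arises from the benzoquinone by enolisation; desilylation; esterification.
- Stereochemistry: the (R)-carbinol comes from the boron aldol of the (S)-4-benzyloxazolidinone imide; the E-alkene from metathesis; the acyl stereocentre from (R)-2-methylbutanoic acid. The succinate α-centre and the four sp3 centres of the cycloadduct are erased.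

Key step: step 9

Remark: the tautomers of a monosubstituted naphthazarin interconvert, so a side chain on either ring is the same compound, drawn here as in the target; (R)-2-methylbutanoic acid is taken as a commercial enantiopure acid.

**Step 1**
Reactants: 1 2-methylbut-3-en-2-ol; 2 (E)-but-2-enal
Product: 3 (E)-4-hydroxy-4-methylpent-2-enal
Conditions: second-generation Hoveyda–Grubbs catalyst, [1,3-bis(2,4,6-trimethylphenyl)imidazolidin-2-ylidene]dichloro(2-isopropoxybenzylidene)ruthenium (2 mol %), 2 (3 equiv), CH2Cl2, 40 °C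
Reagents that add atoms: none
Why: Olefin cross-metathesis between a hindered tertiary allylic alcohol, which homodimerises slowly, and excess enal is driven by loss of propene and should give the thermodynamically favoured E-enal.

**Step 2**
Reactants: 3 (E)-4-hydroxy-4-methylpent-2-enal
Product: 4 (E)-4-methyl-4-(triethylsilyloxy)pent-2-enal
Conditions: Et3SiOTf (1.2 equiv), 2,6-lutidine (1.5 equiv), CH2Cl2, −78 °C
Reagents that add atoms: triethylsilyl trifluoromethanesulfonate, CC[Si](CC)(CC)OS(=O)(=O)C(F)(F)F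
Why: Silyl triflate silylation of the tertiary alcohol should be clean because the enal has no enolisable hydrogen, and the silyl ether masks the hydroxyl against the boron triflate of step 4.

**Step 3**
Reactants: 6 4-tert-butoxy-4-oxobutanoic acid; 5 (S)-4-benzyl-1,3-oxazolidin-2-one
Product: 8 tert-butyl 4-[(4S)-4-benzyl-2-oxo-1,3-oxazolidin-3-yl]-4-oxobutanoate, via mixed pivalic anhydride 7 (not isolated)
Conditions: t-BuCOCl, Et3N, THF, −20 °C; then LiCl, 5, −20 °C → rt
Reagents that add atoms: none
Why: N-Acylation of the oxazolidinone through the mixed pivalic anhydride transfers the unhindered succinyl carbonyl; the tert-butyl ester is chosen because it cannot be attacked by the hydroxyl formed in step 4 (no γ-lactonisation).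

**Step 4**
Reactants: 8 tert-butyl 4-[(4S)-4-benzyl-2-oxo-1,3-oxazolidin-3-yl]-4-oxobutanoate; 4 (E)-4-methyl-4-(triethylsilyloxy)pent-2-enal
Product: 11 tert-butyl (3S,4R,5E)-3-{[(4S)-4-benzyl-2-oxo-1,3-oxazolidin-3-yl]carbonyl}-4-hydroxy-7-methyl-7-(triethylsilyloxy)oct-5-enoate, via (Z)-dibutylboron enolate 9 (not isolated), via dibutylboron aldolate 10 (not isolated)
Conditions: Bu2BOTf (1.1 equiv), i-Pr2NEt (1.3 equiv), CH2Cl2, −78 → 0 °C; 4, −78 → 0 °C; then pH 7 buffer, MeOH, 30% H2O2, 0 °C
Reagents that add atoms: none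
Why: Evans syn-aldol reaction: the (Z)-boron enolate of the imide (enolised at the imide α-carbon, not the ester α-carbon) adds 1,2 to the enal through a closed chair transition state on the face away from the benzyl group, which sets the (4R)-carbinol centre together with the (3S)-centre that is erased later.

**Step 5**
Reactants: 11 tert-butyl (3S,4R,5E)-3-{[(4S)-4-benzyl-2-oxo-1,3-oxazolidin-3-yl]carbonyl}-4-hydroxy-7-methyl-7-(triethylsilyloxy)oct-5-enoate
Product: 12 tert-butyl (3S,4R,5E)-3-{[(4S)-4-benzyl-2-oxo-1,3-oxazolidin-3-yl]carbonyl}-4-(tert-butyldimethylsilyloxy)-7-methyl-7-(triethylsilyloxy)oct-5-enoate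
Conditions: t-BuMe2SiOTf (1.3 equiv), 2,6-lutidine (2 equiv), CH2Cl2, −78 → 0 °C
Reagents that add atoms: tert-butyldimethylsilyl trifluoromethanesulfonate, CC(C)(C)[Si](C)(C)OS(=O)(=O)C(F)(F)F
Why: Standard silyl triflate protection of the secondary alcohol blocks retro-aldol and lactonisation in what follows, and a silyl ether is the poorest leaving group available for the position that will sit next to the furan in step 9; the tert-butyl ester is left alone at low temperature.

**Step 6**
Reactants: 12 tert-butyl (3S,4R,5E)-3-{[(4S)-4-benzyl-2-oxo-1,3-oxazolidin-3-yl]carbonyl}-4-(tert-butyldimethylsilyloxy)-7-methyl-7-(triethylsilyloxy)oct-5-enoate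
Product: 13 (2S,3R,4E)-2-(2-tert-butoxy-2-oxoethyl)-3-(tert-butyldimethylsilyloxy)-6-methyl-6-(triethylsilyloxy)hept-4-enoic acid
Conditions: LiOH·H2O (2 equiv), 30% H2O2 (4 equiv), THF/H2O 3:1, 0 °C; aq Na2SO3; cold 0.5 M HCl to pH 4
Reagents that add atoms: hydrogen peroxide, OO
Why: Hydroperoxide cleavage of the N-acyloxazolidinone attacks the exocyclic carbonyl selectively and should leave the tert-butyl ester and both silyl ethers untouched; the auxiliary is recovered.

**Step 7**
Reactants: 13 (2S,3R,4E)-2-(2-tert-butoxy-2-oxoethyl)-3-(tert-butyldimethylsilyloxy)-6-methyl-6-(triethylsilyloxy)hept-4-enoic acid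
Product: 15 (2S)-2-[(1R,2E)-1-(tert-butyldimethylsilyloxy)-4-methyl-4-(triethylsilyloxy)pent-2-en-1-yl]butanedioic acid, via bis(trimethylsilyl) ester 14 (not isolated)
Conditions: Me3SiOTf (3 equiv), 2,6-lutidine (5 equiv), CH2Cl2, 0 °C → rt; then pH 5 buffer/THF, 0 °C
Reagents that add atoms: none
Why: Silyl triflate-mediated tert-butyl ester cleavage (O-silylation of the ester carbonyl, loss of the tert-butyl cation as isobutene, lutidine as buffer) gives silyl esters that hydrolyse on work-up, which avoids the protic acid that would ionise the tertiary allylic silyl ether or free the γ-hydroxyl.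

**Step 8**
Reactants: 15 (2S)-2-[(1R,2E)-1-(tert-butyldimethylsilyloxy)-4-methyl-4-(triethylsilyloxy)pent-2-en-1-yl]butanedioic acid
Product: 16 (3S)-3-[(1R,2E)-1-(tert-butyldimethylsilyloxy)-4-methyl-4-(triethylsilyloxy)pent-2-en-1-yl]oxolane-2,5-dione
Conditions: DCC (1.05 equiv), CH2Cl2, 0 °C → rt; filtration
Reagents that add atoms: none
Why: Carbodiimide dehydration closes a succinic acid to its five-membered cyclic anhydride under neutral conditions that the silyl ethers tolerate.

**Step 9**
Reactants: 16 (3S)-3-[(1R,2E)-1-(tert-butyldimethylsilyloxy)-4-methyl-4-(triethylsilyloxy)pent-2-en-1-yl]oxolane-2,5-dione; 17 1,4-benzoquinone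
Product: 20 2-[(1R,2E)-1-(tert-butyldimethylsilyloxy)-4-methyl-4-(triethylsilyloxy)pent-2-en-1-yl]-5,8-dihydroxynaphthalene-1,4-dione, via bis(trimethylsilyloxy)furan 18 (not isolated), via oxa-bridged cycloadduct 19 (not isolated)
Conditions: Me3SiOTf (2.2 equiv), Et3N (3 equiv), Et2O, 0 °C → rt; pentane, filtration under argon, evaporation; 17 (1.1 equiv), CH2Cl2, −78 °C → rt; then AcOH, THF/H2O, 0 °C
Reagents that add atoms: none
Why: Soft double enolisation of anhydride 16 gives the aromatic 2,5-bis(trimethylsilyloxy)furan 18, a locked s-cis diene equivalent to a substituted 1,2-bisketene; it should add across one C=C of the benzoquinone in a normal-electron-demand Diels–Alder reaction that forms both carbonyl-to-ring C–C bonds at once, and adduct 19, whose bridgeheads are silyl ketals, collapses on mild acid with loss of hexamethyldisiloxane to an ene-1,4-dione whose two ring-fusion C–H, each flanked by two carbonyls, enolise to the naphthazarin. The closest known reaction type is the Diels–Alder reaction of succinic-anhydride-derived 2,5-bis(trimethylsilyloxy)furans with quinones and other dienophiles, which gives hydroquinones, quinizarin and naphthazarins after bridge opening. The only ring closed is the six-membered quinonoid ring, by intermolecular [4+2] cycloaddition; the oxygen bridge is temporary and the benzenoid ring arises from the benzoquinone by tautomerisation. No new stereocentre survives: the four sp3 centres of 19 and the former α-centre of 16 are erased, and the (R)-carbinol centre from step 4 is a spectator. The selectivity needed is chemoselectivity for cycloaddition at the furan 2,5-positions over conjugate C-arylation through the furan β-carbon, electron transfer to the quinone, or ionisation of the allylic silyloxy group beside the electron-rich furan; it is sought through salt-free, Lewis-acid-free conditions at low temperature, the shielding of the β-carbon by the C3 substituent and the poor leaving-group ability of a silyl ether. Regiochemistry is not at issue, because the benzoquinone is symmetric and the tautomers of a monosubstituted naphthazarin are one compound.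

**Step 10**
Reactants: 20 2-[(1R,2E)-1-(tert-butyldimethylsilyloxy)-4-methyl-4-(triethylsilyloxy)pent-2-en-1-yl]-5,8-dihydroxynaphthalene-1,4-dione
Product: 21 2-[(1R,2E)-1,4-dihydroxy-4-methylpent-2-en-1-yl]-5,8-dihydroxynaphthalene-1,4-dione
Conditions: HF·pyridine, pyridine, THF, 0 °C → rt
Reagents that add atoms: none
Why: Buffered fluoride cleavage of both silyl ethers avoids the basic conditions that naphthazarins do not tolerate, and the E-alkene keeps the two liberated hydroxyls from cyclising onto each other.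

**Step 11**
Reactants: 21 2-[(1R,2E)-1,4-dihydroxy-4-methylpent-2-en-1-yl]-5,8-dihydroxynaphthalene-1,4-dione; 22 (2R)-2-methylbutanoic acid
Product: 23 (1R,2E)-1-(5,8-dihydroxy-1,4-dioxo-1,4-dihydronaphthalen-2-yl)-4-hydroxy-4-methylpent-2-en-1-yl (2R)-2-methylbutanoate
Conditions: DCC (1.3 equiv), 4-(dimethylamino)pyridine (0.1 equiv), CH2Cl2, 0 °C
Reagents that add atoms: none
Why: Steglich esterification should acylate only the secondary allylic hydroxyl, since the tertiary alcohol is hindered and the peri-hydroxyls are tied up in hydrogen bonds to the quinone carbonyls, as in the usual side-chain acylation of shikonin-type naphthazarins; low temperature and catalytic base limit epimerisation of the acid α-centre.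

**Compound list**

1 | 2-methylbut-3-en-2-ol | C=CC(C)(C)O | starting material
2 | (E)-but-2-enal (crotonaldehyde) | C/C=C/C=O | starting material
3 | (E)-4-hydroxy-4-methylpent-2-enal | CC(C)(O)/C=C/C=O | intermediate
4 | (E)-4-methyl-4-(triethylsilyloxy)pent-2-enal | CC[Si](CC)(CC)OC(C)(C)/C=C/C=O | intermediate
5 | (S)-4-benzyl-1,3-oxazolidin-2-one | O=C1N[C@@H](Cc2ccccc2)CO1 | starting material
6 | 4-tert-butoxy-4-oxobutanoic acid (mono-tert-butyl succinate) | CC(C)(C)OC(=O)CCC(=O)O | starting material
7 | 4-tert-butoxy-4-oxobutanoic pivalic anhydride | CC(C)(C)OC(=O)CCC(=O)OC(=O)C(C)(C)C | intermediate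
8 | tert-butyl 4-[(4S)-4-benzyl-2-oxo-1,3-oxazolidin-3-yl]-4-oxobutanoate | CC(C)(C)OC(=O)CCC(=O)N1[C@@H](Cc2ccccc2)COC1=O | intermediate
9 | (Z)-dibutylboron enolate of 8 | CC(C)(C)OC(=O)C/C=C(\OB(CCCC)CCCC)N1[C@@H](Cc2ccccc2)COC1=O | intermediate
10 | dibutylboron aldolate of 11 | CC(C)(C)OC(=O)C[C@H](C(=O)N1[C@@H](Cc2ccccc2)COC1=O)[C@H](OB(CCCC)CCCC)/C=C/C(C)(C)O[Si](CC)(CC)CC | intermediate
11 | tert-butyl (3S,4R,5E)-3-{[(4S)-4-benzyl-2-oxo-1,3-oxazolidin-3-yl]carbonyl}-4-hydroxy-7-methyl-7-(triethylsilyloxy)oct-5-enoate | CC(C)(C)OC(=O)C[C@H](C(=O)N1[C@@H](Cc2ccccc2)COC1=O)[C@H](O)/C=C/C(C)(C)O[Si](CC)(CC)CC | intermediate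
12 | tert-butyl (3S,4R,5E)-3-{[(4S)-4-benzyl-2-oxo-1,3-oxazolidin-3-yl]carbonyl}-4-(tert-butyldimethylsilyloxy)-7-methyl-7-(triethylsilyloxy)oct-5-enoate | CC(C)(C)OC(=O)C[C@H](C(=O)N1[C@@H](Cc2ccccc2)COC1=O)[C@H](O[Si](C)(C)C(C)(C)C)/C=C/C(C)(C)O[Si](CC)(CC)CC | intermediate
13 | (2S,3R,4E)-2-(2-tert-butoxy-2-oxoethyl)-3-(tert-butyldimethylsilyloxy)-6-methyl-6-(triethylsilyloxy)hept-4-enoic acid | CC(C)(C)OC(=O)C[C@H](C(=O)O)[C@H](O[Si](C)(C)C(C)(C)C)/C=C/C(C)(C)O[Si](CC)(CC)CC | intermediate
14 | bis(trimethylsilyl) (2S)-2-[(1R,2E)-1-(tert-butyldimethylsilyloxy)-4-methyl-4-(triethylsilyloxy)pent-2-en-1-yl]butanedioate | C[Si](C)(C)OC(=O)C[C@H](C(=O)O[Si](C)(C)C)[C@H](O[Si](C)(C)C(C)(C)C)/C=C/C(C)(C)O[Si](CC)(CC)CC | intermediate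
15 | (2S)-2-[(1R,2E)-1-(tert-butyldimethylsilyloxy)-4-methyl-4-(triethylsilyloxy)pent-2-en-1-yl]butanedioic acid | OC(=O)C[C@H](C(=O)O)[C@H](O[Si](C)(C)C(C)(C)C)/C=C/C(C)(C)O[Si](CC)(CC)CC | intermediate
16 | (3S)-3-[(1R,2E)-1-(tert-butyldimethylsilyloxy)-4-methyl-4-(triethylsilyloxy)pent-2-en-1-yl]oxolane-2,5-dione | O=C1C[C@H](C(=O)O1)[C@H](O[Si](C)(C)C(C)(C)C)/C=C/C(C)(C)O[Si](CC)(CC)CC | intermediate
17 | 1,4-benzoquinone | O=C1C=CC(=O)C=C1 | starting material
18 | 3-[(1R,2E)-1-(tert-butyldimethylsilyloxy)-4-methyl-4-(triethylsilyloxy)pent-2-en-1-yl]-2,5-bis(trimethylsilyloxy)furan | CC(C)(C)[Si](C)(C)O[C@H](/C=C/C(C)(C)O[Si](CC)(CC)CC)c1cc(O[Si](C)(C)C)oc1O[Si](C)(C)C | intermediate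
19 | 2-[(1R,2E)-1-(tert-butyldimethylsilyloxy)-4-methyl-4-(triethylsilyloxy)pent-2-en-1-yl]-1,4-bis(trimethylsilyloxy)-1,4,4a,8a-tetrahydro-1,4-epoxynaphthalene-5,8-dione (mixture of diastereomers at the four ring sp3 centres) | CC(C)(C)[Si](C)(C)O[C@H](/C=C/C(C)(C)O[Si](CC)(CC)CC)C1=CC2(O[Si](C)(C)C)OC1(O[Si](C)(C)C)C1C2C(=O)C=CC1=O | intermediate
20 | 2-[(1R,2E)-1-(tert-butyldimethylsilyloxy)-4-methyl-4-(triethylsilyloxy)pent-2-en-1-yl]-5,8-dihydroxynaphthalene-1,4-dione | CC(C)(C)[Si](C)(C)O[C@H](/C=C/C(C)(C)O[Si](CC)(CC)CC)C1=CC(=O)c2c(O)ccc(O)c2C1=O | intermediate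
21 | 2-[(1R,2E)-1,4-dihydroxy-4-methylpent-2-en-1-yl]-5,8-dihydroxynaphthalene-1,4-dione | O[C@H](/C=C/C(C)(C)O)C1=CC(=O)c2c(O)ccc(O)c2C1=O | intermediate
22 | (2R)-2-methylbutanoic acid | CC[C@@H](C)C(=O)O | starting material
23 | (1R,2E)-1-(5,8-dihydroxy-1,4-dioxo-1,4-dihydronaphthalen-2-yl)-4-hydroxy-4-methylpent-2-en-1-yl (2R)-2-methylbutanoate | CC[C@@H](C)C(=O)O[C@H](/C=C/C(C)(C)O)C1=CC(=O)c2c(O)ccc(O)c2C1=O | target

**Step count and risks**

Total step count: 11. Longest linear sequence: 10 steps (steps 1, 2 and 4 to 11, from 2-methylbut-3-en-2-ol).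

Steps most likely to fail:

1. Step 9. What may go wrong: ionisation or elimination of the allylic silyloxy group that sits next to the electron-rich furan (erosion of the carbinol configuration, diene formation), or electron transfer and conjugate C-arylation of the quinone through the furan β-carbon in place of cycloaddition. The fallback moves the side chain from the diene to the dienophile; the same compound results because the two rings of a naphthazarin are tautomerically equivalent. It sets out from 4 and comes back at 20. 2-Bromo-1,4-dimethoxybenzene is converted (n-BuLi; ZnCl2; n-BuLi; N,N,N',N'-tetraethylethylenediamine, toluene) into butyl(2,5-dimethoxyphenyl)zinc F1. F1 is added to 4 under catalysis by (−)-3-exo-morpholinoisoborneol, which directs aryl transfer to the Si face of the aldehyde, to give (1R,2E)-1-(2,5-dimethoxyphenyl)-4-methyl-4-(triethylsilyloxy)pent-2-en-1-ol F2. Silylation (t-BuMe2SiOTf, 2,6-lutidine) gives the silyl ether F3, and oxidative demethylation with (NH4)2Ce(NO3)6 in MeCN/H2O at 0 °C gives the benzoquinone F4. 2,5-Bis(trimethylsilyloxy)furan F5, made from succinic anhydride with Me3SiOTf/Et3N, should add to the unsubstituted C=C of F4 to give the oxa-bridged cycloadduct F6. The AcOH work-up of step 9 then turns F6 into 20.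

2. Step 7. What may go wrong: silyl triflate-induced loss or migration of a silyl ether followed by irreversible γ-lactonisation, or ionisation of the tertiary allylic silyl ether. The fallback closes the anhydride by neighbouring-group participation instead of deprotection and dehydration. It sets out from 13 and comes back at 16, bypassing 15. The free acid of 13 is converted under neutral conditions with 1-chloro-N,N,2-trimethylprop-1-en-1-amine (CH2Cl2, 2,6-di-tert-butylpyridine, 0 °C → rt) into the acid chloride F7. The carbonyl oxygen of the tert-butyl ester attacks the acyl chloride in a five-membered closure, and loss of tert-butyl chloride gives 16 directly. This is the pathway known from the closure of N-Boc amino acid chlorides to N-carboxyanhydrides.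

3. Step 10. What may go wrong: slow cleavage of the hindered secondary silyl ether flanked by the quinone and the alkene, so that during the long exposure the liberated allylic alcohols ionise (allylic transposition, dehydration) or the quinone is attacked. The fallback puts the ester in place before the chromophore exists, so that the last step is only the cleavage of the tertiary triethylsilyl ether. It sets out from 4 and comes back at 23. The alcohol F2 of the first fallback is esterified with 22 (DCC, 4-(dimethylamino)pyridine, CH2Cl2) to the ester F8. Oxidation with (NH4)2Ce(NO3)6 gives the quinone ester F9. Cycloaddition with the furan F5 gives the oxa-bridged cycloadduct F10, which collapses (AcOH, THF/H2O) to the triethylsilyl-protected naphthazarin ester F11. Pyridinium p-toluenesulfonate in MeOH at 0 °C then gives 23.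

**Further compounds**

F1 | step 9 | butyl(2,5-dimethoxyphenyl)zinc | CCCC[Zn]c1cc(OC)ccc1OC
F2 | step 9 | (1R,2E)-1-(2,5-dimethoxyphenyl)-4-methyl-4-(triethylsilyloxy)pent-2-en-1-ol | O[C@H](/C=C/C(C)(C)O[Si](CC)(CC)CC)c1cc(OC)ccc1OC
F3 | step 9 | tert-butyl{[(1R,2E)-1-(2,5-dimethoxyphenyl)-4-methyl-4-(triethylsilyloxy)pent-2-en-1-yl]oxy}dimethylsilane | CC(C)(C)[Si](C)(C)O[C@H](/C=C/C(C)(C)O[Si](CC)(CC)CC)c1cc(OC)ccc1OC
F4 | step 9 | 2-[(1R,2E)-1-(tert-butyldimethylsilyloxy)-4-methyl-4-(triethylsilyloxy)pent-2-en-1-yl]cyclohexa-2,5-diene-1,4-dione | CC(C)(C)[Si](C)(C)O[C@H](/C=C/C(C)(C)O[Si](CC)(CC)CC)C1=CC(=O)C=CC1=O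
F5 | step 9 | 2,5-bis(trimethylsilyloxy)furan | C[Si](C)(C)Oc1ccc(O[Si](C)(C)C)o1
F6 | step 9 | 6-[(1R,2E)-1-(tert-butyldimethylsilyloxy)-4-methyl-4-(triethylsilyloxy)pent-2-en-1-yl]-1,4-bis(trimethylsilyloxy)-1,4,4a,8a-tetrahydro-1,4-epoxynaphthalene-5,8-dione | CC(C)(C)[Si](C)(C)O[C@H](/C=C/C(C)(C)O[Si](CC)(CC)CC)C1=CC(=O)C2C(C1=O)C3(O[Si](C)(C)C)C=CC2(O[Si](C)(C)C)O3
F7 | step 7 | tert-butyl (3S,4R,5E)-4-(tert-butyldimethylsilyloxy)-3-(chlorocarbonyl)-7-methyl-7-(triethylsilyloxy)oct-5-enoate | CC(C)(C)OC(=O)C[C@H](C(Cl)=O)[C@H](O[Si](C)(C)C(C)(C)C)/C=C/C(C)(C)O[Si](CC)(CC)CC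
F8 | step 10 | (1R,2E)-1-(2,5-dimethoxyphenyl)-4-methyl-4-(triethylsilyloxy)pent-2-en-1-yl (2R)-2-methylbutanoate | CC[C@@H](C)C(=O)O[C@H](/C=C/C(C)(C)O[Si](CC)(CC)CC)c1cc(OC)ccc1OC
F9 | step 10 | (1R,2E)-1-(3,6-dioxocyclohexa-1,4-dien-1-yl)-4-methyl-4-(triethylsilyloxy)pent-2-en-1-yl (2R)-2-methylbutanoate | CC[C@@H](C)C(=O)O[C@H](/C=C/C(C)(C)O[Si](CC)(CC)CC)C1=CC(=O)C=CC1=O
F10 | step 10 | (1R,2E)-1-[5,8-dioxo-1,4-bis(trimethylsilyloxy)-1,4,4a,5,8,8a-hexahydro-1,4-epoxynaphthalen-6-yl]-4-methyl-4-(triethylsilyloxy)pent-2-en-1-yl (2R)-2-methylbutanoate | CC[C@@H](C)C(=O)O[C@H](/C=C/C(C)(C)O[Si](CC)(CC)CC)C1=CC(=O)C2C(C1=O)C3(O[Si](C)(C)C)C=CC2(O[Si](C)(C)C)O3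
F11 | step 10 | (1R,2E)-1-(5,8-dihydroxy-1,4-dioxo-1,4-dihydronaphthalen-2-yl)-4-methyl-4-(triethylsilyloxy)pent-2-en-1-yl (2R)-2-methylbutanoate | CC[C@@H](C)C(=O)O[C@H](/C=C/C(C)(C)O[Si](CC)(CC)CC)C1=CC(=O)c2c(O)ccc(O)c2C1=O
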